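**Plan**

- Retrosynthesis: the C12–C13 bond is cut first (α-substituted butenolide from an α-phenylthio-γ-butyrolactone enolate and a C12 iodide). Then the C6–O and C9–O bonds are cut together, back to a ring B 6,8-diene and O2. The diene is traced to (+)-sclareolide.
- Enabling feature: on ring B the C6 acetoxy and C9 hydroxyl groups are 1,4-related and both α, flanking C7–C8. This is the imprint of an O2 adduct across C6=C7–C8=C9.
- Forward order: rings A and B come intact from sclareolide. C8=C9 alkene, C7 ketone, dienyl triflate and its reduction give the diene. The peroxide ring closes in step 7 and is opened by base to the 9-hydroxy-7-en-6-one. Li/NH3 reduction, acetylation, C12 iodide, lactone alkylation and sulfoxide elimination finish the route.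
- Stereochemistry: C5 and C10 come from sclareolide. C9 (kept) and C6 arise by α-face cycloaddition anti to the C10 methyl. C6 is then re-set as the equatorial 6α-alcohol and C8 is set by axial β-protonation in the dissolving-metal step.

Key step: step 7

Remark: labdane numbering is used. The target is read as 6α-acetoxy, 9α-hydroxy, 8α-methyl (8β-H), 5α-H, 10β-methyl. Sulfide 22 and sulfoxide 23 are mixtures at C13 (and sulfur), which is harmless because C13 becomes trigonal.

**Route**

Step 1
Reactants: 1 (+)-sclareolide
Product: 2 methyl 13,14,15,16-tetranorlabd-8-en-12-oate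
Conditions: H2SO4 (cat.), MeOH, reflux
Reagents that add atoms: methanol, CO
Why: Acid-catalysed alkyl–oxygen cleavage of the tertiary lactone (E1) with Fischer esterification of the freed acid, under conditions that equilibrate the alkene isomers, should leave mainly the tetrasubstituted C8=C9 isomer, the most stable one; minor C7=C8 and exocyclic isomers are removed on AgNO3-impregnated silica and resubmitted.

Step 2
Reactants: 2 methyl 13,14,15,16-tetranorlabd-8-en-12-oate
Product: 3 13,14,15,16-tetranorlabd-8-en-12-ol
Conditions: LiAlH4, THF, 0 °C → rt; Na2SO4·10H2O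
Reagents that add atoms: none
Why: Hydride reduction of the ester gives the primary alcohol, and the tetrasubstituted alkene is inert to the reagent.

Step 3
Reactants: 3 13,14,15,16-tetranorlabd-8-en-12-ol
Product: 4 12-(tert-butyldimethylsilyloxy)-13,14,15,16-tetranorlabd-8-ene
Conditions: tert-butyldimethylsilyl chloride, imidazole, DMF, rt
Reagents that add atoms: tert-butyldimethylsilyl chloride, CC(C)(C)[Si](C)(C)Cl
Why: Silylation of the unhindered primary hydroxyl gives an ether that should withstand the chromium oxidant, amide bases, palladium/formate, singlet oxygen and Li/NH3.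

Step 4
Reactants: 4 12-(tert-butyldimethylsilyloxy)-13,14,15,16-tetranorlabd-8-ene
Product: 5 12-(tert-butyldimethylsilyloxy)-13,14,15,16-tetranorlabd-8-en-7-one
Conditions: CrO3, 3,5-dimethylpyrazole, CH2Cl2, −20 °C
Reagents that add atoms: chromium trioxide, O=[Cr](=O)=O
Why: Allylic oxidation with the CrO3–3,5-dimethylpyrazole complex should turn the ring methylene C7, whose axial C–H bond overlaps with the C8=C9 π bond, into the conjugated ketone, whereas C11 is shielded by the quaternary C10 and the C8 methyl offers only a primary position.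

Step 5
Reactants: 5 12-(tert-butyldimethylsilyloxy)-13,14,15,16-tetranorlabd-8-en-7-one
Product: 7 12-(tert-butyldimethylsilyloxy)-13,14,15,16-tetranorlabda-6,8-dien-7-yl trifluoromethanesulfonate, via lithium dienolate 6 (not isolated)
Conditions: LiN(iPr)2, THF, −78 °C; N-phenylbis(trifluoromethanesulfonimide), −78 → 0 °C; aq. NH4Cl
Reagents that add atoms: N-phenylbis(trifluoromethanesulfonimide), O=S(=O)(N(c1ccccc1)S(=O)(=O)C(F)(F)F)C(F)(F)F
Why: Kinetic deprotonation of the enone at the α' carbon C6 by the lithium amide gives the cross-conjugated dienolate, which is O-sulfonylated (enol triflate formation) with the C6=C7 and C8=C9 double bonds already in their final positions.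

Step 6
Reactants: 7 12-(tert-butyldimethylsilyloxy)-13,14,15,16-tetranorlabda-6,8-dien-7-yl trifluoromethanesulfonate
Product: 8 12-(tert-butyldimethylsilyloxy)-13,14,15,16-tetranorlabda-6,8-diene
Conditions: Pd(OAc)2 (cat.), PPh3, n-Bu3N, HCO2H, DMF, 60 °C
Reagents that add atoms: none
Why: Palladium-catalysed formate reduction of the dienyl triflate (oxidative addition of zerovalent palladium to the C7–O bond, formate exchange, loss of CO2, C–H reductive elimination) replaces the triflate by hydrogen without moving either double bond.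

Step 7
Reactants: 8 12-(tert-butyldimethylsilyloxy)-13,14,15,16-tetranorlabda-6,8-diene; 9 dioxygen
Product: 10 6α,9α-epidioxy-12-(tert-butyldimethylsilyloxy)-13,14,15,16-tetranorlabd-7-ene
Conditions: O2, hν (visible light), 5,10,15,20-tetraphenylporphyrin (cat.), CH2Cl2, −20 °C
Reagents that add atoms: none
Why: The excited sensitiser passes its triplet energy to ground-state dioxygen, and the singlet oxygen formed adds across C6 and C9 of the diene in a concerted, suprafacial [4+2] cycloaddition (hetero-Diels–Alder reaction), making the C6–O and C9–O bonds in one event. The closest known reaction type is the photooxygenation of homoannular steroid 5,7-dienes and of α-terpinene to their endoperoxides. The six-membered 1,2-dioxene ring (C6–O–O–C9–C8=C7) closes by this intermolecular [4+2] cycloaddition, which turns ring B into a 2,3-dioxabicyclo[2.2.2]oct-5-ene. Both new stereocentres, C6 and C9, are fixed by the face of approach: the axial C10 methyl, helped by the axial C4 methyl, covers the β face, so both oxygens should arrive on the α face. The step needs periselectivity for cycloaddition over the ene reaction and α-face selectivity; the first rests on the diene being locked cisoid within ring B (helped by low temperature and an aprotic solvent), the second on the angular methyl group, and the silyl ether is inert to singlet oxygen.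

Step 8
Reactants: 10 6α,9α-epidioxy-12-(tert-butyldimethylsilyloxy)-13,14,15,16-tetranorlabd-7-ene
Product: 11 9α-hydroxy-12-(tert-butyldimethylsilyloxy)-13,14,15,16-tetranorlabd-7-en-6-one
Conditions: 1,8-diazabicyclo[5.4.0]undec-7-ene (0.2 equiv), CH2Cl2, 0 °C → rt
Reagents that add atoms: none
Why: Kornblum–DeLaMare rearrangement: the base removes H6, the only hydrogen on a peroxide-bearing carbon, the O–O bond breaks, C6 becomes the enone carbonyl and O9 stays on the fully substituted C9 as the tertiary alcohol with its α configuration untouched.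

Step 9
Reactants: 11 9α-hydroxy-12-(tert-butyldimethylsilyloxy)-13,14,15,16-tetranorlabd-7-en-6-one
Product: 14 12-(tert-butyldimethylsilyloxy)-13,14,15,16-tetranorlabdane-6α,9α-diol, via lithium alkoxide 12 (not isolated), via saturated hydroxy ketone 13 (not isolated)
Conditions: LiN(SiMe3)2 (1.0 equiv), THF, −78 °C; Li (excess), NH3(l)/THF, −78 °C; then MeOH, −78 → −33 °C; NH4Cl
Reagents that add atoms: none
Why: Dissolving-metal conjugate reduction followed by ketone reduction: the C9 hydroxyl is first made its lithium alkoxide so that it cannot leave from the adjacent C8 carbanion, C8 is then protonated by ammonia axially on the β face (the stereoelectronically required direction in the chair-like intermediate, as in the reduction of steroidal 8-en-11-ones), which places the methyl group equatorial (8α), and once methanol releases the ketone it is reduced under equilibrating conditions to the equatorial 6α-alcohol, the epimer free of 1,3-diaxial contact with the C4 and C10 methyl groups.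

Step 10
Reactants: 14 12-(tert-butyldimethylsilyloxy)-13,14,15,16-tetranorlabdane-6α,9α-diol
Product: 15 6α-acetoxy-12-(tert-butyldimethylsilyloxy)-13,14,15,16-tetranorlabdan-9α-ol
Conditions: Ac2O, pyridine, 4-dimethylaminopyridine (cat.), CH2Cl2, 0 °C → rt
Reagents that add atoms: acetic anhydride, CC(=O)OC(C)=O
Why: Nucleophile-catalysed acylation esterifies the secondary equatorial 6α-hydroxyl, while the tertiary C9 hydroxyl next to the quaternary C10 should stay free.

Step 11
Reactants: 15 6α-acetoxy-12-(tert-butyldimethylsilyloxy)-13,14,15,16-tetranorlabdan-9α-ol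
Product: 16 6α-acetoxy-13,14,15,16-tetranorlabdane-9α,12-diol
Conditions: HF·pyridine, THF, 0 °C → rt
Reagents that add atoms: none
Why: Fluoride-mediated cleavage of the primary silyl ether under buffered, non-basic conditions should leave the acetate and the tertiary alcohol alone.

Step 12
Reactants: 16 6α-acetoxy-13,14,15,16-tetranorlabdane-9α,12-diol
Product: 17 6α-acetoxy-12-iodo-13,14,15,16-tetranorlabdan-9α-ol
Conditions: I2, PPh3, imidazole, CH2Cl2, 0 °C
Reagents that add atoms: iodine, [I][I]
Why: Appel-type iodination: the primary alcohol forms the alkoxyphosphonium ion and is displaced by iodide (SN2), while the hindered tertiary alcohol should not react at 0 °C in the presence of imidazole.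

Step 13
Reactants: 18 α-bromo-γ-butyrolactone (racemic); 19 thiophenol
Product: 20 α-(phenylthio)-γ-butyrolactone (racemic)
Conditions: Et3N, CH2Cl2, 0 °C → rt
Reagents that add atoms: none
Why: SN2 displacement of the α-bromide by the thiolate gives the sulfenylated lactone, whose stereocentre is of no consequence.

Step 14
Reactants: 17 6α-acetoxy-12-iodo-13,14,15,16-tetranorlabdan-9α-ol; 20 α-(phenylthio)-γ-butyrolactone
Product: 22 6α-acetoxy-9α-hydroxy-13-(phenylsulfanyl)labdan-16,15-olide, via lithium enolate 21 (not isolated)
Conditions: 20 (1.6 equiv), LiN(SiMe3)2 (1.5 equiv), THF, −78 °C; then 17, DMPU, −78 → 0 °C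
Reagents that add atoms: none
Why: SN2 alkylation of the sulfur-stabilised lactone enolate by the primary iodide forms the C12–C13 bond; the base is kept in deficit to the lactone so that no amide remains to touch the acetate, the enolate is too weak a base to deprotonate the hindered tertiary alcohol, and the new C13 centre needs no control.

Step 15
Reactants: 22 6α-acetoxy-9α-hydroxy-13-(phenylsulfanyl)labdan-16,15-olide
Product: 24 6α-acetoxy-9α-hydroxylabd-13-en-16,15-olide (CNP0205088.2), via sulfoxide 23 (not isolated)
Conditions: mCPBA (1.0 equiv), toluene, −40 °C; then pyridine, 110 °C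
Reagents that add atoms: none
Why: Sulfide-to-sulfoxide oxidation and thermal syn-elimination of benzenesulfenic acid (sulfoxide pyrolysis), which in α-sulfinyl γ-lactones runs preferentially into the ring, should give the endocyclic α-substituted butenolide, the conjugated and more stable regioisomer.

**Compound list**

1 | (+)-sclareolide | C1C[C@@](C)(OC(=O)C3)[C@H]3[C@@]2(C)CCCC(C)(C)[C@H]12 | starting material
2 | methyl 13,14,15,16-tetranorlabd-8-en-12-oate | C1CC(C)=C(CC(=O)OC)[C@@]2(C)CCCC(C)(C)[C@H]12 | intermediate
3 | 13,14,15,16-tetranorlabd-8-en-12-ol | C1CC(C)=C(CCO)[C@@]2(C)CCCC(C)(C)[C@H]12 | intermediate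
4 | 12-(tert-butyldimethylsilyloxy)-13,14,15,16-tetranorlabd-8-ene | C1CC(C)=C(CCO[Si](C)(C)C(C)(C)C)[C@@]2(C)CCCC(C)(C)[C@H]12 | intermediate
5 | 12-(tert-butyldimethylsilyloxy)-13,14,15,16-tetranorlabd-8-en-7-one | C1C(=O)C(C)=C(CCO[Si](C)(C)C(C)(C)C)[C@@]2(C)CCCC(C)(C)[C@H]12 | intermediate
6 | lithium 6,8-dien-7-olate of 5 | C1=C([O-])C(C)=C(CCO[Si](C)(C)C(C)(C)C)[C@@]2(C)CCCC(C)(C)[C@H]12.[Li+] | intermediate (not isolated)
7 | 12-(tert-butyldimethylsilyloxy)-13,14,15,16-tetranorlabda-6,8-dien-7-yl trifluoromethanesulfonate | C1=C(OS(=O)(=O)C(F)(F)F)C(C)=C(CCO[Si](C)(C)C(C)(C)C)[C@@]2(C)CCCC(C)(C)[C@H]12 | intermediate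
8 | 12-(tert-butyldimethylsilyloxy)-13,14,15,16-tetranorlabda-6,8-diene | C1=CC(C)=C(CCO[Si](C)(C)C(C)(C)C)[C@@]2(C)CCCC(C)(C)[C@H]12 | intermediate
9 | dioxygen | O=O | starting material
10 | 6α,9α-epidioxy-12-(tert-butyldimethylsilyloxy)-13,14,15,16-tetranorlabd-7-ene | O3[C@H]1C=C(C)[C@](O3)(CCO[Si](C)(C)C(C)(C)C)[C@@]2(C)CCCC(C)(C)[C@H]12 | intermediate
11 | 9α-hydroxy-12-(tert-butyldimethylsilyloxy)-13,14,15,16-tetranorlabd-7-en-6-one | O=C1C=C(C)[C@](O)(CCO[Si](C)(C)C(C)(C)C)[C@@]2(C)CCCC(C)(C)[C@H]12 | intermediate
12 | lithium 9-alkoxide of 11 | O=C1C=C(C)[C@]([O-])(CCO[Si](C)(C)C(C)(C)C)[C@@]2(C)CCCC(C)(C)[C@H]12.[Li+] | intermediate (not isolated)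
13 | 9α-hydroxy-12-(tert-butyldimethylsilyloxy)-13,14,15,16-tetranorlabdan-6-one (8β-H; present as its lithium alkoxide) | O=C1C[C@@H](C)[C@](O)(CCO[Si](C)(C)C(C)(C)C)[C@@]2(C)CCCC(C)(C)[C@H]12 | intermediate (not isolated)
14 | 12-(tert-butyldimethylsilyloxy)-13,14,15,16-tetranorlabdane-6α,9α-diol | O[C@H]1C[C@@H](C)[C@](O)(CCO[Si](C)(C)C(C)(C)C)[C@@]2(C)CCCC(C)(C)[C@H]12 | intermediate
15 | 6α-acetoxy-12-(tert-butyldimethylsilyloxy)-13,14,15,16-tetranorlabdan-9α-ol | CC(=O)O[C@H]1C[C@@H](C)[C@](O)(CCO[Si](C)(C)C(C)(C)C)[C@@]2(C)CCCC(C)(C)[C@H]12 | intermediate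
16 | 6α-acetoxy-13,14,15,16-tetranorlabdane-9α,12-diol | CC(=O)O[C@H]1C[C@@H](C)[C@](O)(CCO)[C@@]2(C)CCCC(C)(C)[C@H]12 | intermediate
17 | 6α-acetoxy-12-iodo-13,14,15,16-tetranorlabdan-9α-ol | CC(=O)O[C@H]1C[C@@H](C)[C@](O)(CCI)[C@@]2(C)CCCC(C)(C)[C@H]12 | intermediate
18 | α-bromo-γ-butyrolactone (racemic) | O=C1OCCC1Br | starting material
19 | thiophenol | Sc1ccccc1 | starting material
20 | α-(phenylthio)-γ-butyrolactone (racemic) | O=C1OCCC1Sc1ccccc1 | intermediate
21 | lithium enolate of 20 | [Li+].[O-]C1=C(Sc2ccccc2)CCO1 | intermediate (not isolated)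
22 | 6α-acetoxy-9α-hydroxy-13-(phenylsulfanyl)labdan-16,15-olide (C13 epimers) | CC(=O)O[C@H]1C[C@@H](C)[C@](O)(CCC2(Sc3ccccc3)CCOC2=O)[C@@]2(C)CCCC(C)(C)[C@H]12 | intermediate
23 | 6α-acetoxy-9α-hydroxy-13-(phenylsulfinyl)labdan-16,15-olide | CC(=O)O[C@H]1C[C@@H](C)[C@](O)(CCC2(S(=O)c3ccccc3)CCOC2=O)[C@@]2(C)CCCC(C)(C)[C@H]12 | intermediate (not isolated)
24 | 6α-acetoxy-9α-hydroxylabd-13-en-16,15-olide (CNP0205088.2) | CC(=O)O[C@H]1C[C@@H](C)[C@](O)(CCC2=CCOC2=O)[C@@]2(C)CCCC(C)(C)[C@H]12 | target

**Count and risks**

Total step count: 15. Longest linear sequence: 14 steps (steps 1–12, 14 and 15, from sclareolide); step 13 is a one-step side branch.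

Steps most likely to fail:

Step 9. The C9 oxygen may be lost by β-elimination from the C8 carbanion, which lies antiperiplanar to the axial C9–O bond, or C8 may be protonated from the α face. The fallback sets out from 11 and comes back at 14, and accepts the loss instead of fighting it. Li in NH3 without prior alkoxide formation, quenched with NH4Cl, is expected to expel the hydroxyl and give 12-(tert-butyldimethylsilyloxy)-13,14,15,16-tetranorlabd-8-en-6-one F1. Li/NH3/MeOH then reduces the ketone to the equatorial alcohol 12-(tert-butyldimethylsilyloxy)-13,14,15,16-tetranorlabd-8-en-6α-ol F2. mCPBA with NaHCO3 should epoxidise from the α face, anti to the C10 methyl and guided by the 6α-hydroxyl, to 8α,9α-epoxy-12-(tert-butyldimethylsilyloxy)-13,14,15,16-tetranorlabdan-6α-ol F3. LiEt3BH in THF at reflux should open the epoxide trans-diaxially, hydride entering at C8 from the β face, which returns the 9α-alcohol with 8β-H, that is diol 14.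

Step 7. The ene reaction (hydrogen abstraction at C5, at the C8 methyl or at C11) may compete with cycloaddition, and the peroxide may be over-oxidised on long irradiation. The fallback sets out from 8 and comes back at 10 without new compounds. Ground-state dioxygen is added in the dark under catalysis by the one-electron oxidant tris(4-bromophenyl)aminium hexachloroantimonate, (4-BrC6H4)3N·SbCl6, in CH2Cl2 at −78 °C. This is a radical-cation chain in which the diene radical cation captures triplet O2 and closes to the same endoperoxide, with no ene channel and the same α-face preference.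

Step 1. Migration of the double bond into the tetrasubstituted position may be incomplete, leaving an isomer mixture that is hard to separate, and prolonged acid may start skeletal shifts. The fallback sets out from 1 and comes back at 3. LiAlH4 gives 13,14,15,16-tetranorlabdane-8α,12-diol F4. Ac2O in pyridine acetylates only the primary hydroxyl to 8α-hydroxy-13,14,15,16-tetranorlabdan-12-yl acetate F5. PPh3/I2 in CH2Cl2, a reagent that dehydrates such tertiary 8α-alcohols regioselectively to the tetrasubstituted alkene, gives 13,14,15,16-tetranorlabd-8-en-12-yl acetate F6; an ester is used at C12 so that the C8 cation is not trapped as the cyclic ether. K2CO3 in MeOH then frees alcohol 3.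

**Further compounds**

F1 | step 9 | 12-(tert-butyldimethylsilyloxy)-13,14,15,16-tetranorlabd-8-en-6-one | O=C1CC(C)=C(CCO[Si](C)(C)C(C)(C)C)[C@@]2(C)CCCC(C)(C)[C@H]12
F2 | step 9 | 12-(tert-butyldimethylsilyloxy)-13,14,15,16-tetranorlabd-8-en-6α-ol | O[C@H]1CC(C)=C(CCO[Si](C)(C)C(C)(C)C)[C@@]2(C)CCCC(C)(C)[C@H]12
F3 | step 9 | 8α,9α-epoxy-12-(tert-butyldimethylsilyloxy)-13,14,15,16-tetranorlabdan-6α-ol | O[C@H]1C[C@@]3(C)O[C@@]3(CCO[Si](C)(C)C(C)(C)C)[C@@]2(C)CCCC(C)(C)[C@H]12
F0 | step 7 | none | none
F4 | step 1 | 13,14,15,16-tetranorlabdane-8α,12-diol | C1C[C@@](C)(O)[C@H](CCO)[C@@]2(C)CCCC(C)(C)[C@H]12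
F5 | step 1 | 8α-hydroxy-13,14,15,16-tetranorlabdan-12-yl acetate | C1C[C@@](C)(O)[C@H](CCOC(C)=O)[C@@]2(C)CCCC(C)(C)[C@H]12
F6 | step 1 | 13,14,15,16-tetranorlabd-8-en-12-yl acetate | C1CC(C)=C(CCOC(C)=O)[C@@]2(C)CCCC(C)(C)[C@H]12
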